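Numbering: ring carbons C1–C14 (C1 ring-fusion CH, C14 lactone O–CH, C10 acetoxy carbon), C15 α-carbon, C16 carbonyl, C17 exocyclic methylene. The route rests on the C1–C14 bond, where carbinol C14 adjoins C1 carrying the C15(=C17)–C16 unit of the lactone ring: the homoallylic alcohol pattern of a [2,3]-Wittig shift. A 17-membered allyl propargyl ether (C14–O–C17; C15=C1 with C2 trans to C17; C12≡C13; C10 silyl ether; C16 aryl ether) contracts in one operation to the 14-membered carbocycle, forming C1–C14, the C15=C17 methylene and both anti ring-fusion stereocentres. Farnesol supplies C1–C10; the alkyne later becomes the E C12-methyl alkene and C16 the lactone carbonyl.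

Key step: step 13

Remark (sense of the chiral base): which enantiomer of the lithium amide is matched with C10 in a 17-membered ring cannot be predicted with confidence; the one that a small-scale trial shows to give 17 would be used.

Remark (sense of the propargylation): the (R)-phosphoric acid is assumed to give the (R)-carbinol from the enal, by analogy with aryl and alkenyl aldehydes; the configuration of 4 would be checked by MTPA ester analysis before going on.

Step 1
Reactants: 1 (2E,6E)-farnesol
Product: 2 (2E,6E)-farnesal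
Conditions: TEMPO (10 mol %), PhI(OAc)2 (1.1 equiv), CH2Cl2, rt
Reagents that add atoms: none
Why: Nitroxyl-catalysed oxidation with PhI(OAc)2 as terminal oxidant should convert the primary allylic alcohol into the enal without touching the trisubstituted alkenes or isomerising the conjugated E double bond.

Step 2
Reactants: 2 (2E,6E)-farnesal; 3 allenylboronic acid pinacol ester
Product: 4 (4R,5E,9E)-6,10,14-trimethylpentadeca-5,9,13-trien-1-yn-4-ol
Conditions: (R)-3,3'-bis(2,4,6-triisopropylphenyl)-1,1'-binaphthyl-2,2'-diyl hydrogen phosphate (5 mol %), 4 Å MS, toluene, −20 °C; aqueous work-up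
Reagents that add atoms: none
Why: Chiral phosphoric acid-catalysed propargylboration should proceed through a closed six-membered SE2' transition state in which the catalyst activates the boronate and shields one aldehyde face, so that C10 is set as R by catalyst control while C11–C13 arrive as the homopropargyl unit.

Step 3
Reactants: 4 (4R,5E,9E)-6,10,14-trimethylpentadeca-5,9,13-trien-1-yn-4-ol
Product: 5 tert-butyldimethyl{[(4R,5E,9E)-6,10,14-trimethylpentadeca-5,9,13-trien-1-yn-4-yl]oxy}silane
Conditions: TBSCl, imidazole, DMF, rt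
Reagents that add atoms: tert-butyldimethylsilyl chloride, CC(C)(C)[Si](C)(C)Cl
Why: Imidazole-promoted silylation of the secondary allylic alcohol is routine and leaves the C10 configuration untouched.

Step 4
Reactants: 5 tert-butyldimethyl{[(4R,5E,9E)-6,10,14-trimethylpentadeca-5,9,13-trien-1-yn-4-yl]oxy}silane
Product: 7 tert-butyl{[(4R,5E,9E)-12-(3,3-dimethyloxiran-2-yl)-6,10-dimethyldodeca-5,9-dien-1-yn-4-yl]oxy}dimethylsilane (both epoxide epimers), via bromohydrin 6 (not isolated)
Conditions: NBS (1.1 equiv), THF/H2O, 0 °C; then K2CO3, MeOH, rt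
Reagents that add atoms: water, O; N-bromosuccinimide, O=C1CCC(=O)N1Br, supplies the bromine of intermediate 6 only
Why: Bromohydrin formation with NBS in aqueous THF is selective for the terminal trisubstituted alkene of a polyprenyl chain (the alkene beside the silyloxy carbon is deactivated and the mid-chain one is shielded in the aqueous medium), and K2CO3 in methanol then closes the bromohydrin to the epoxide.

Step 5
Reactants: 7 terminal epoxide
Product: 8 (4E,8E,10R)-10-[(tert-butyldimethylsilyl)oxy]-4,8-dimethyltrideca-4,8-dien-12-ynal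
Conditions: H5IO6 (1.2 equiv), THF/Et2O, 0 °C, 30 min
Reagents that add atoms: none
Why: Periodic acid should open the epoxide to the vicinal diol and cleave it in the same flask to the C1 aldehyde and acetone (oxidative glycol cleavage), the short time at 0 °C keeping the secondary silyl ether intact.

Step 6
Reactants: 8 (4E,8E,10R)-10-[(tert-butyldimethylsilyl)oxy]-4,8-dimethyltrideca-4,8-dien-12-ynal; 9 methyl acrylate
Product: 10 methyl (6E,10E,12R)-12-[(tert-butyldimethylsilyl)oxy]-3-hydroxy-6,10-dimethyl-2-methylidenepentadeca-6,10-dien-14-ynoate (both C3 epimers)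
Conditions: 1,4-diazabicyclo[2.2.2]octane (1 equiv), methyl acrylate (4 equiv), 1,4-dioxane/H2O (1:1), rt, 2–3 d
Reagents that add atoms: none
Why: In the Morita–Baylis–Hillman reaction the amine adds to the acrylate, the zwitterionic enolate adds to the unhindered aliphatic aldehyde and the amine is expelled, which attaches C15–C17 to C1; the new carbinol centre is of no consequence because C1 becomes sp2 in step 7.

Step 7
Reactants: 10 Morita–Baylis–Hillman adduct
Product: 11 methyl (2Z,6E,10E,12R)-2-(bromomethyl)-12-[(tert-butyldimethylsilyl)oxy]-6,10-dimethylpentadeca-2,6,10-trien-14-ynoate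
Conditions: NBS (1.5 equiv), Me2S (1.8 equiv), CH2Cl2, 0 °C → rt
Reagents that add atoms: N-bromosuccinimide, O=C1CCC(=O)N1Br
Why: Corey–Kim-type activation of the allylic alcohol as its alkoxysulfonium salt and SN2' attack of bromide at the methylene carbon should give the rearranged primary bromide with the thermodynamically preferred geometry, in which C2 is trans to the ester carbon (the future C17) and cis to CH2Br (the future C16).

Step 8
Reactants: 11 allylic bromide
Product: 12 methyl (2E,6E,10E,12R)-12-[(tert-butyldimethylsilyl)oxy]-2-[(4-methoxyphenoxy)methyl]-6,10-dimethylpentadeca-2,6,10-trien-14-ynoate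
Conditions: 4-methoxyphenol (1.2 equiv), K2CO3, acetone, rt
Reagents that add atoms: 4-methoxyphenol, COc1ccc(O)cc1
Why: Williamson SN2 alkylation of the phenoxide by the primary allylic bromide keeps the alkene geometry and places on C16 an aryl ether that, unlike a benzylic ether, offers no acidic ArCH2–O site able to compete in step 13.

Step 9
Reactants: 12 aryloxymethyl enoate
Product: 13 (2Z,6E,10E,12R)-12-[(tert-butyldimethylsilyl)oxy]-2-[(4-methoxyphenoxy)methyl]-6,10-dimethylpentadeca-2,6,10-trien-14-yn-1-ol
Conditions: i-Bu2AlH (2.5 equiv), CH2Cl2, −78 °C; Rochelle salt work-up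
Reagents that add atoms: none
Why: 1,2-Reduction of the α,β-unsaturated ester by the aluminium hydride at low temperature should give the C17 allylic alcohol without touching the silyl ether, the aryl ether or the alkyne.

Step 10
Reactants: 13 allylic alcohol
Product: 14 tert-butyl{[(4R,5E,9E,13E)-15-chloro-14-[(4-methoxyphenoxy)methyl]-6,10-dimethylpentadeca-5,9,13-trien-1-yn-4-yl]oxy}dimethylsilane
Conditions: NCS (1.3 equiv), Me2S (1.5 equiv), CH2Cl2, −20 → 0 °C
Reagents that add atoms: N-chlorosuccinimide, O=C1CCC(=O)N1Cl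
Why: In the Corey–Kim chlorination chloride displaces dimethyl sulfoxide from the primary alkoxysulfonium salt by SN2 under neutral conditions, so the allylic chloride should form without transposition to the more hindered C1 terminus and without change of geometry.

Step 11
Reactants: 14 allylic chloride with terminal alkyne
Product: 15 (5R,6E,10E,14E)-5-[(tert-butyldimethylsilyl)oxy]-16-chloro-15-[(4-methoxyphenoxy)methyl]-7,11-dimethylhexadeca-6,10,14-trien-2-yn-1-ol
Conditions: LiN(i-Pr)2 (1.1 equiv), THF, −78 °C; (CH2O)n, −78 → 0 °C; then H2O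
Reagents that add atoms: formaldehyde (as paraformaldehyde), C=O
Why: The terminal alkyne is by far the most acidic site, so the hindered non-nucleophilic amide should form the lithium acetylide at −78 °C without attacking the allylic chloride (which has no β-hydrogen for elimination), and addition to formaldehyde adds C14 as the propargylic alcohol (acetylide hydroxymethylation).

Step 12
Reactants: 15 hydroxy chloride
Product: 16 (3Z,7E,11E,13R)-13-[(tert-butyldimethylsilyl)oxy]-3-[(4-methoxyphenoxy)methyl]-7,11-dimethyl-1-oxacycloheptadeca-3,7,11-trien-15-yne (C2 trans to C17 across C15=C1)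
Conditions: EtMgBr (1.05 equiv), THF, 0 °C; then slow addition into THF/HMPA, 60 °C, final 0.005 M
Reagents that add atoms: none
Why: In this intramolecular Williamson etherification the HMPA-activated bromomagnesium alkoxide at C14 displaces the primary allylic chloride at C17, which has no β-hydrogen to lose, and slow addition at high dilution should favour the 17-membered ring over oligomers.

Step 13
Reactants: 16 17-membered allyl propargyl ether
Product: 17 (1R,5R,6E,10E,14R)-5-[(tert-butyldimethylsilyl)oxy]-14-[3-(4-methoxyphenoxy)prop-1-en-2-yl]-7,11-dimethylcyclotetradeca-6,10-dien-2-yn-1-ol (target numbering: C14 carbinol, C12≡C13, C1 bearing the C15(=C17)C16 unit, C1/C14 anti)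
Conditions: C2-symmetric lithium bis(1-phenylethyl)amide (from the amine and n-BuLi, 2.5 equiv, enantiomer giving 17), THF, −35 → −20 °C; then H2O
Reagents that add atoms: none
Why: The lithium amide removes one of the two C14 protons, the only C–H in the molecule that is both propargylic and next to oxygen, and the carbanion attacks C1 through a five-membered envelope transition state while the O–C17 bond breaks, so that C1–C14 forms, C15=C1 becomes the C15=C17 methylene and C14 becomes an alkoxide. The closest known reaction type is the [2,3]-Wittig ring contraction of macrocyclic allyl propargyl ethers to 14-membered propargylic carbinols with lithium amide bases, chiral ones included. The 14-membered ring closes by transannular bond formation inside the existing 17-membered ring (a three-atom ring contraction through a five-centre transition state), not by an end-to-end cyclisation. The C1/C14 relative configuration (anti, later the trans ring fusion) follows from the alkene geometry, C2 trans to C17, with the alkynyl branch exo on the envelope; the absolute sense follows from the chiral amide, which chooses between the two diastereotopic C14 protons and hence the face of C1 that is attacked, C10 being too remote to decide this alone. The step needs deprotonation at C14 and not at the allylic C16/C17 or the propargylic C11 positions, which the higher acidity of the α-oxy propargylic site and the absence of any benzylic ether should secure, and it needs the [2,3]- over the [1,2]-shift, which the low temperature should secure.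

Step 14
Reactants: 17 14-membered propargylic alcohol
Product: 19 (1R,2Z,5R,6E,10E,14R)-5-[(tert-butyldimethylsilyl)oxy]-3-iodo-14-[3-(4-methoxyphenoxy)prop-1-en-2-yl]-7,11-dimethylcyclotetradeca-2,6,10-trien-1-ol, via vinylalanate 18 (not isolated)
Conditions: NaAlH2(OCH2CH2OMe)2 (3 equiv), THF, 0 °C → rt; then I2, THF, −78 → −20 °C
Reagents that add atoms: iodine, II; NaAlH2(OCH2CH2OMe)2, [Na+].COCCO[AlH2-]OCCOC, supplies the aluminate unit of intermediate 18 only
Why: The C14 alkoxide binds aluminium and hydride is delivered to C13 (trans-hydroalumination of a propargylic alcohol), giving a five-membered vinylalanate with aluminium on C12 whose C–Al bond iodine should cleave with retention, so that iodine sits on C12 cis to C14.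

Step 15
Reactants: 19 vinyl iodide
Product: 20 (1S,2E,5R,6E,10E,14R)-5-[(tert-butyldimethylsilyl)oxy]-14-[3-(4-methoxyphenoxy)prop-1-en-2-yl]-3,7,11-trimethylcyclotetradeca-2,6,10-trien-1-ol
Conditions: Me2CuLi (from MeLi and CuI, 6 equiv), Et2O, 0 °C
Reagents that add atoms: lithium dimethylcuprate, [Li+].C[Cu-]C
Why: Cuprate cross-coupling of a vinyl iodide proceeds with retention of geometry, so the methyl group should end up cis to C14 and the C12=C13 alkene E, the excess reagent covering deprotonation of the free hydroxyl.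

Step 16
Reactants: 20 aryl ether
Product: 21 (1S,2E,5R,6E,10E,14R)-5-[(tert-butyldimethylsilyl)oxy]-14-(3-hydroxyprop-1-en-2-yl)-3,7,11-trimethylcyclotetradeca-2,6,10-trien-1-ol
Conditions: (NH4)2Ce(NO3)6 (2.5 equiv), pyridine, MeCN/H2O (4:1), 0 °C
Reagents that add atoms: none
Why: In this oxidative dearylation tetravalent cerium oxidises the electron-rich 4-methoxyphenyl ether by single-electron transfer and water attacks the arene radical cation, releasing benzoquinone and the C16 alcohol, while the less easily oxidised alkenes and the buffered silyl ether should survive.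

Step 17
Reactants: 21 2-methylene-1,4-diol
Product: 24 (3aR,6E,10E,12R,14E,15aS)-12-[(tert-butyldimethylsilyl)oxy]-6,10,14-trimethyl-3-methylidene-3a,4,5,8,9,12,13,15a-octahydrocyclotetradeca[b]furan-2(3H)-one, via hydroxy enal 22 (not isolated), via lactol 23 (not isolated)
Conditions: TEMPO (20 mol %), PhI(OAc)2 (2.5 equiv), CH2Cl2, rt
Reagents that add atoms: none
Why: Nitroxyl-catalysed oxidation is selective for the primary allylic alcohol at C16 over the secondary C14 alcohol, the hydroxy enal closes to the five-membered lactol and this is oxidised on to the lactone (oxidative lactonisation of a 1,4-diol), leaving C1 and C14 untouched.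

Step 18
Reactants: 24 silyl-protected lactone
Product: 25 (3aR,6E,10E,12R,14E,15aS)-12-hydroxy-6,10,14-trimethyl-3-methylidene-3a,4,5,8,9,12,13,15a-octahydrocyclotetradeca[b]furan-2(3H)-one
Conditions: HF·pyridine, pyridine, THF, 0 °C → rt
Reagents that add atoms: none
Why: Fluoride cleavage of the silyl ether under buffered, weakly acidic conditions should avoid base-induced conjugate addition to the methylene lactone and leave the C10 configuration unchanged.

Step 19
Reactants: 25 hydroxy lactone
Product: 26 (3aR,6E,10E,12R,14E,15aS)-6,10,14-trimethyl-3-methylidene-2-oxo-2,3,3a,4,5,8,9,12,13,15a-decahydrocyclotetradeca[b]furan-12-yl acetate (CNP0206931.1)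
Conditions: Ac2O, pyridine, DMAP (cat.), CH2Cl2, 0 °C → rt
Reagents that add atoms: acetic anhydride, CC(=O)OC(C)=O
Why: DMAP-catalysed acylation of the secondary allylic alcohol should give the acetate with retention at C10 and complete the target.

Compound list

1 | (2E,6E)-farnesol | OC/C=C(\C)CC/C=C(\C)CCC=C(C)C | starting material
2 | (2E,6E)-farnesal | O=C/C=C(\C)CC/C=C(\C)CCC=C(C)C | intermediate
3 | allenylboronic acid pinacol ester | C=C=CB1OC(C)(C)C(C)(C)O1 | starting material
4 | (4R,5E,9E)-6,10,14-trimethylpentadeca-5,9,13-trien-1-yn-4-ol | C#CC[C@@H](O)/C=C(\C)CC/C=C(\C)CCC=C(C)C | intermediate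
5 | tert-butyldimethylsilyl ether of 4 | C#CC[C@@H](O[Si](C)(C)C(C)(C)C)/C=C(\C)CC/C=C(\C)CCC=C(C)C | intermediate
6 | terminal bromohydrin of 5: (6E,10E,12R)-3-bromo-12-[(tert-butyldimethylsilyl)oxy]-2,6,10-trimethylpentadeca-6,10-dien-14-yn-2-ol, both C3 epimers | C#CC[C@@H](O[Si](C)(C)C(C)(C)C)/C=C(\C)CC/C=C(\C)CCC(Br)C(C)(C)O | intermediate
7 | terminal epoxide: tert-butyl{[(4R,5E,9E)-12-(3,3-dimethyloxiran-2-yl)-6,10-dimethyldodeca-5,9-dien-1-yn-4-yl]oxy}dimethylsilane, both epoxide epimers | C#CC[C@@H](O[Si](C)(C)C(C)(C)C)/C=C(\C)CC/C=C(\C)CCC1OC1(C)C | intermediate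
8 | (4E,8E,10R)-10-[(tert-butyldimethylsilyl)oxy]-4,8-dimethyltrideca-4,8-dien-12-ynal | C#CC[C@@H](O[Si](C)(C)C(C)(C)C)/C=C(\C)CC/C=C(\C)CCC=O | intermediate
9 | methyl acrylate | C=CC(=O)OC | starting material
10 | methyl (6E,10E,12R)-12-[(tert-butyldimethylsilyl)oxy]-3-hydroxy-6,10-dimethyl-2-methylidenepentadeca-6,10-dien-14-ynoate, both C3 epimers | C#CC[C@@H](O[Si](C)(C)C(C)(C)C)/C=C(\C)CC/C=C(\C)CCC(O)C(=C)C(=O)OC | intermediate
11 | methyl (2Z,6E,10E,12R)-2-(bromomethyl)-12-[(tert-butyldimethylsilyl)oxy]-6,10-dimethylpentadeca-2,6,10-trien-14-ynoate | C#CC[C@@H](O[Si](C)(C)C(C)(C)C)/C=C(\C)CC/C=C(\C)CC/C=C(\CBr)C(=O)OC | intermediate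
12 | methyl (2E,6E,10E,12R)-12-[(tert-butyldimethylsilyl)oxy]-2-[(4-methoxyphenoxy)methyl]-6,10-dimethylpentadeca-2,6,10-trien-14-ynoate | C#CC[C@@H](O[Si](C)(C)C(C)(C)C)/C=C(\C)CC/C=C(\C)CC/C=C(\COc1ccc(OC)cc1)C(=O)OC | intermediate
13 | (2Z,6E,10E,12R)-12-[(tert-butyldimethylsilyl)oxy]-2-[(4-methoxyphenoxy)methyl]-6,10-dimethylpentadeca-2,6,10-trien-14-yn-1-ol | C#CC[C@@H](O[Si](C)(C)C(C)(C)C)/C=C(\C)CC/C=C(\C)CC/C=C(\COc1ccc(OC)cc1)CO | intermediate
14 | tert-butyl{[(4R,5E,9E,13E)-15-chloro-14-[(4-methoxyphenoxy)methyl]-6,10-dimethylpentadeca-5,9,13-trien-1-yn-4-yl]oxy}dimethylsilane | C#CC[C@@H](O[Si](C)(C)C(C)(C)C)/C=C(\C)CC/C=C(\C)CC/C=C(\COc1ccc(OC)cc1)CCl | intermediate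
15 | (5R,6E,10E,14E)-5-[(tert-butyldimethylsilyl)oxy]-16-chloro-15-[(4-methoxyphenoxy)methyl]-7,11-dimethylhexadeca-6,10,14-trien-2-yn-1-ol | OCC#CC[C@@H](O[Si](C)(C)C(C)(C)C)/C=C(\C)CC/C=C(\C)CC/C=C(\COc1ccc(OC)cc1)CCl | intermediate
16 | (3Z,7E,11E,13R)-13-[(tert-butyldimethylsilyl)oxy]-3-[(4-methoxyphenoxy)methyl]-7,11-dimethyl-1-oxacycloheptadeca-3,7,11-trien-15-yne | O1C/C(COc2ccc(OC)cc2)=C/CC/C(C)=C/CC/C(C)=C/[C@H](O[Si](C)(C)C(C)(C)C)CC#CC1 | intermediate
17 | (1R,5R,6E,10E,14R)-5-[(tert-butyldimethylsilyl)oxy]-14-[3-(4-methoxyphenoxy)prop-1-en-2-yl]-7,11-dimethylcyclotetradeca-6,10-dien-2-yn-1-ol | O[C@H]1C#CC[C@@H](O[Si](C)(C)C(C)(C)C)/C=C(\C)CC/C=C(\C)CC[C@@H]1C(=C)COc2ccc(OC)cc2 | intermediate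
18 | sodium vinylalanate of 17: five-membered O14–Al–C12=C13–C14 ring, aluminium carrying two 2-methoxyethoxy groups | [Na+].COCCO[Al-]2(OCCOC)O[C@H]1/C=C2/C[C@@H](O[Si](C)(C)C(C)(C)C)/C=C(\C)CC/C=C(\C)CC[C@@H]1C(=C)COc3ccc(OC)cc3 | intermediate
19 | (1R,2Z,5R,6E,10E,14R)-5-[(tert-butyldimethylsilyl)oxy]-3-iodo-14-[3-(4-methoxyphenoxy)prop-1-en-2-yl]-7,11-dimethylcyclotetradeca-2,6,10-trien-1-ol | O[C@H]1/C=C(\I)C[C@@H](O[Si](C)(C)C(C)(C)C)/C=C(\C)CC/C=C(\C)CC[C@@H]1C(=C)COc2ccc(OC)cc2 | intermediate
20 | (1S,2E,5R,6E,10E,14R)-5-[(tert-butyldimethylsilyl)oxy]-14-[3-(4-methoxyphenoxy)prop-1-en-2-yl]-3,7,11-trimethylcyclotetradeca-2,6,10-trien-1-ol | O[C@H]1/C=C(\C)C[C@@H](O[Si](C)(C)C(C)(C)C)/C=C(\C)CC/C=C(\C)CC[C@@H]1C(=C)COc2ccc(OC)cc2 | intermediate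
21 | (1S,2E,5R,6E,10E,14R)-5-[(tert-butyldimethylsilyl)oxy]-14-(3-hydroxyprop-1-en-2-yl)-3,7,11-trimethylcyclotetradeca-2,6,10-trien-1-ol | O[C@H]1/C=C(\C)C[C@@H](O[Si](C)(C)C(C)(C)C)/C=C(\C)CC/C=C(\C)CC[C@@H]1C(=C)CO | intermediate
22 | hydroxy enal: 21 with the C16 CH2OH oxidised to CHO | O[C@H]1/C=C(\C)C[C@@H](O[Si](C)(C)C(C)(C)C)/C=C(\C)CC/C=C(\C)CC[C@@H]1C(=C)C=O | intermediate
23 | lactol: C16 hemiacetal closed onto the C14 oxygen, both anomers | C=C1C(O)O[C@H]2/C=C(\C)C[C@@H](O[Si](C)(C)C(C)(C)C)/C=C(\C)CC/C=C(\C)CC[C@H]12 | intermediate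
24 | (3aR,6E,10E,12R,14E,15aS)-12-[(tert-butyldimethylsilyl)oxy]-6,10,14-trimethyl-3-methylidene-3a,4,5,8,9,12,13,15a-octahydrocyclotetradeca[b]furan-2(3H)-one | C=C1C(=O)O[C@H]2/C=C(\C)C[C@@H](O[Si](C)(C)C(C)(C)C)/C=C(\C)CC/C=C(\C)CC[C@H]12 | intermediate
25 | (3aR,6E,10E,12R,14E,15aS)-12-hydroxy-6,10,14-trimethyl-3-methylidene-3a,4,5,8,9,12,13,15a-octahydrocyclotetradeca[b]furan-2(3H)-one | C=C1C(=O)O[C@H]2/C=C(\C)C[C@@H](O)/C=C(\C)CC/C=C(\C)CC[C@H]12 | intermediate
26 | CNP0206931.1: (3aR,6E,10E,12R,14E,15aS)-6,10,14-trimethyl-3-methylidene-2-oxo-2,3,3a,4,5,8,9,12,13,15a-decahydrocyclotetradeca[b]furan-12-yl acetate; target numbering 1R,10R,14S | C=C1C(=O)O[C@H]2/C=C(\C)C[C@@H](OC(C)=O)/C=C(\C)CC/C=C(\C)CC[C@H]12 | target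

Total step count: 19. Longest linear sequence: 19 steps, from (2E,6E)-farnesol.

Steps most likely to fail

Step 13. The chiral amide may discriminate poorly between the two faces, so that the two anti diastereomers (differing in the sense of C1/C14 relative to C10) form together, or proton abstraction may occur away from C14. Fallback: setting out from hydroxy chloride 15, the propargylic alcohol would be oxidised with MnO2 in CH2Cl2 to the ynal, (5R,6E,10E,14E)-5-[(tert-butyldimethylsilyl)oxy]-16-chloro-15-[(4-methoxyphenoxy)methyl]-7,11-dimethylhexadeca-6,10,14-trien-2-ynal F1. This would be cyclised at high dilution with CrCl2 in THF, with a chiral oxazoline–sulfonamide ligand if reagent control of the absolute sense is wanted (intramolecular Nozaki–Hiyama allylation). The allylchromium formed at C17 adds through its γ-carbon C1 to the C14 aldehyde in a chair transition state, which forms the same C1–C14 bond, moves the alkene to C15=C17 and is anti-selective. The route is rejoined at 17.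

Step 12. Intermolecular etherification to oligomers, or SN2' attack at C1, may outpace closure of the 17-membered ring. Fallback: setting out from chloride 14, intermolecular Williamson etherification with but-2-yn-1-ol and NaH in THF/DMF would give the C17 but-2-yn-1-yl ether F2. C-methylation of its terminal alkyne (n-BuLi, THF, −78 °C; MeI) would give the doubly methyl-capped diyne F3. Ring-closing alkyne metathesis of F3 with Mo(≡CC6H4OMe-4)(OSiPh3)3 in toluene over 5 Å MS at high dilution, with loss of but-2-yne, would then close the ring at C12≡C13 instead of at the ether. The route is rejoined at 16.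

Step 11. The allylic chloride may be consumed by the base, by the acetylide or by the new alkoxide before the cyclisation. Fallback: setting out from allylic alcohol 13, the C17 hydroxyl would be masked as the tetrahydropyran-2-yl ether F4 (3,4-dihydro-2H-pyran, PPTS, CH2Cl2). The alkyne would be hydroxymethylated with no electrophile present (n-BuLi, THF, −78 °C; (CH2O)n) to give the propargylic alcohol F5. This would be converted into the propargylic bromide F6 (CBr4, PPh3, CH2Cl2), and the acetal removed (PPTS, MeOH) to give the C17-hydroxy C14-bromide F7. F7 would be closed with NaH in THF at high dilution, the C17 alkoxide now displacing the C14 bromide (etherification with reversed polarity). The route is rejoined at 16.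

Further compounds

F1 | step 13 | (5R,6E,10E,14E)-5-[(tert-butyldimethylsilyl)oxy]-16-chloro-15-[(4-methoxyphenoxy)methyl]-7,11-dimethylhexadeca-6,10,14-trien-2-ynal | O=CC#CC[C@@H](O[Si](C)(C)C(C)(C)C)/C=C(\C)CC/C=C(\C)CC/C=C(\COc1ccc(OC)cc1)CCl
F2 | step 12 | C17 but-2-yn-1-yl ether derived from 14 (chloride replaced by OCH2C≡CCH3) | C#CC[C@@H](O[Si](C)(C)C(C)(C)C)/C=C(\C)CC/C=C(\C)CC/C=C(\COc1ccc(OC)cc1)COCC#CC
F3 | step 12 | F2 with the terminal alkyne C-methylated | CC#CC[C@@H](O[Si](C)(C)C(C)(C)C)/C=C(\C)CC/C=C(\C)CC/C=C(\COc1ccc(OC)cc1)COCC#CC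
F4 | step 11 | C17 tetrahydropyran-2-yl ether of 13 | C#CC[C@@H](O[Si](C)(C)C(C)(C)C)/C=C(\C)CC/C=C(\C)CC/C=C(\COc1ccc(OC)cc1)COC1CCCCO1
F5 | step 11 | F4 hydroxymethylated at the alkyne terminus (C14 CH2OH) | OCC#CC[C@@H](O[Si](C)(C)C(C)(C)C)/C=C(\C)CC/C=C(\C)CC/C=C(\COc1ccc(OC)cc1)COC1CCCCO1
F6 | step 11 | C14 propargylic bromide of F5 | BrCC#CC[C@@H](O[Si](C)(C)C(C)(C)C)/C=C(\C)CC/C=C(\C)CC/C=C(\COc1ccc(OC)cc1)COC1CCCCO1
F7 | step 11 | F6 without the tetrahydropyranyl group (C17 OH, C14 Br) | BrCC#CC[C@@H](O[Si](C)(C)C(C)(C)C)/C=C(\C)CC/C=C(\C)CC/C=C(\COc1ccc(OC)cc1)CO
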